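**Retrosynthetic overview**
1. Feature used: in the benzopyran, O1 (on C8a) and the C6–OH are para, and C4 sits on C4a next to C8a. C4a is the only arene carbon that carries neither methyl nor oxygen. This pattern is what an ipso-oxygenation/1,2-alkyl shift (NIH-shift pattern) of a para-alkylphenol leaves behind.
2. Key disconnection: the C4–C4a bond is traced back to a C4–C8a bond, so the chroman-6-ol comes from a 1-oxaspiro[4.5]deca-6,9-dien-8-one. A dienone–phenol ring expansion (five- to six-membered O-ring) forms the dihydropyran and the hydroquinone ring together, as the last event.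
3. The spirodienone comes from a 4-alkyl-2,3,6-trimethylphenol with the tertiary carbinol in its chain, by oxidative dearomatising spiroetherification (O1–C8a bond). The spiro-tetrahydrofuran is the first ring formed.
4. The alkylphenol comes from (R)-geranyllinalool and 4-iodo-2,3,6-trimethylphenol by hydroboration/B-alkyl Suzuki–Miyaura coupling, without protecting groups.
5. C2 is set before any ring exists, by enantioselective Cu-catalysed SN2′ borylation/oxidation of geranylgeranyl methyl carbonate. Its C–O bond is never broken afterwards.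

Key step: step 6

Assumption: the enantiomer of the chiral NHC ligand in step 2 is chosen so that boron is delivered to the alkene face leading to (S)-3 and hence (R)-4. Compound 9 is carried as a mixture of its C5 (spiro) epimers, because C5 becomes sp2 in step 6.

Step 1
Reactants: 1 (2E,6E,10E)-geranylgeraniol
Product: 2 (2E,6E,10E)-geranylgeranyl methyl carbonate
Conditions: ClCO2Me (1.5 equiv), pyridine (3 equiv), CH2Cl2, 0 °C
Reagents that add atoms: methyl chloroformate, COC(=O)Cl
Why: Plain O-acylation of a primary allylic alcohol (carbonate formation) that leaves the E-alkenes untouched and creates no stereocenter.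

Step 2
Reactants: 2 (2E,6E,10E)-geranylgeranyl methyl carbonate
Product: 4 (R)-geranyllinalool, via tertiary allylboronate 3 (not isolated)
Conditions: B2pin2 (1.5 equiv), Cu(OTf)2 (5 mol %), chiral C1-symmetric imidazolinium salt (NHC precursor, 5.5 mol %), NaOMe (0.3 equiv), DME, −30 °C; then 30% H2O2, 2 M NaOH, THF, 0 °C
Reagents that add atoms: bis(pinacolato)diboron, CC1(C)OB(OC1(C)C)B1OC(C)(C)C(C)(C)O1 (boryl group of 3 only); hydrogen peroxide, OO (oxygen of 4)
Why: In this enantioselective Cu-catalysed SN2′ allylic borylation the chiral NHC–Cu–Bpin species adds only across the carbonate-activated C2=C3 alkene and expels carbonate, so the defined E geometry and the ligand fix the boron-bearing quaternary carbon, and the stereoretentive boron-to-oxygen 1,2-shift with peroxide turns it into the (R)-carbinol.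

Step 3
Reactants: 5 2,3,6-trimethylphenol
Product: 6 4-iodo-2,3,6-trimethylphenol
Conditions: NIS (1.05 equiv), TFA (10 mol %), MeCN, 0 °C → rt
Reagents that add atoms: N-iodosuccinimide, O=C1CCC(=O)N1I
Why: Electrophilic aromatic iodination goes para to the hydroxyl group, the only free position that the OH activates, because both ortho positions carry methyl.

Step 4
Reactants: 4 (R)-geranyllinalool; 6 4-iodo-2,3,6-trimethylphenol
Product: 8 4-[(3R,6E,10E)-3-hydroxy-3,7,11,15-tetramethylhexadeca-6,10,14-trien-1-yl]-2,3,6-trimethylphenol, via B-alkyl-9-BBN adduct 7 (not isolated)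
Conditions: 9-BBN (1.5 equiv), THF, 0 °C → rt; then 6, PdCl2(dppf)·CH2Cl2 (5 mol %), 3 M aq NaOH (3 equiv), THF/DMF, 50 °C, degassed
Reagents that add atoms: 9-borabicyclo[3.3.1]nonane, [H]B1C2CCCC1CCC2 (boryl group of 7 only; only hydrogen stays in 8)
Why: In this hydroboration/B-alkyl Suzuki–Miyaura sequence 9-BBN adds anti-Markovnikov to the monosubstituted vinyl group far faster than to the three trisubstituted alkenes, and the primary alkylborane couples with the aryl iodide without touching the carbinol carbon.

Step 5
Reactants: 8 4-[(3R,6E,10E)-3-hydroxy-3,7,11,15-tetramethylhexadeca-6,10,14-trien-1-yl]-2,3,6-trimethylphenol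
Product: 9 (2R)-2,6,7,9-tetramethyl-2-[(3E,7E)-4,8,12-trimethyltrideca-3,7,11-trien-1-yl]-1-oxaspiro[4.5]deca-6,9-dien-8-one (both C5 epimers)
Conditions: PhI(OAc)2 (1.1 equiv), MeCN, 0 °C, Ar
Reagents that add atoms: none
Why: In this hypervalent-iodine oxidative dearomatisation (phenol spiroetherification) the phenol binds iodine(III) and the tethered tertiary hydroxyl attacks the para carbon in a 5-exo mode faster than acetate or the remote alkenes can, the C2–O bond stays intact, and the new spiro centre may form as a mixture because it is erased later.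

Step 6
Reactants: 9 (2R)-2,6,7,9-tetramethyl-2-[(3E,7E)-4,8,12-trimethyltrideca-3,7,11-trien-1-yl]-1-oxaspiro[4.5]deca-6,9-dien-8-one
Product: 10 (R)-α-tocotrienol
Conditions: MeAlCl2 (1.5 equiv, 1 M in hexanes), CH2Cl2 (0.02 M), −78 → −20 °C, Ar; aq Rochelle salt
Reagents that add atoms: none
Why: Dienone–phenol rearrangement, the laboratory counterpart of the NIH shift: MeAlCl2 binds the C8 carbonyl oxygen and turns the cross-conjugated dienone into an oxy-pentadienyl cation with charge at C6 and C10, the two carbons that flank the spiro centre C5. The ring CH2 (future C4) then shifts 1,2 from C5 to C10, and carbon rather than oxygen migrates because the ether oxygen that stays behind stabilises the cation developing at C5 as an oxocarbenium ion; the closest known reactions are the acid-induced rearrangements of p-quinols and p-quinol ethers to 2-alkylhydroquinone derivatives and the ring expansions of spiro[4.5]decadienones. The mode of ring formation is enlargement of the spiro-tetrahydrofuran to the dihydropyran by this 1,2-shift (no exo or endo closure), and loss of the C10 proton regenerates the arene with O1 and OH para. The site selectivity needed is secured by the substrate, since a shift to C6 gives a methyl-blocked cation that cannot aromatise and reverts, while C10 bears the only ring hydrogen, so both spiro epimers should funnel into one constitution. No stereocenter is created: C2 keeps all four of its bonds and stays (R), and the spiro centre disappears. Chemoselectivity over the three trisubstituted alkenes rests on the carbonyl being the most Lewis-basic site and on the Al–CH3 bond consuming the released proton as methane, so that no Brønsted acid accumulates.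

**Compound list**
1 | (2E,6E,10E)-geranylgeraniol | CC(C)=CCC/C(C)=C/CC/C(C)=C/CC/C(C)=C/CO | starting material
2 | (2E,6E,10E)-geranylgeranyl methyl carbonate | CC(C)=CCC/C(C)=C/CC/C(C)=C/CC/C(C)=C/COC(=O)OC | intermediate
3 | (S)-2-[(6E,10E)-3,7,11,15-tetramethylhexadeca-1,6,10,14-tetraen-3-yl]-4,4,5,5-tetramethyl-1,3,2-dioxaborolane | CC(C)=CCC/C(C)=C/CC/C(C)=C/CC[C@@](C)(B1OC(C)(C)C(C)(C)O1)C=C | intermediate
4 | (R)-geranyllinalool, (3R,6E,10E)-3,7,11,15-tetramethylhexadeca-1,6,10,14-tetraen-3-ol | CC(C)=CCC/C(C)=C/CC/C(C)=C/CC[C@@](C)(O)C=C | intermediate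
5 | 2,3,6-trimethylphenol | Cc1ccc(C)c(O)c1C | starting material
6 | 4-iodo-2,3,6-trimethylphenol | Cc1cc(I)c(C)c(C)c1O | intermediate
7 | (6E,10E)-1-(9-borabicyclo[3.3.1]nonan-9-yl)-3,7,11,15-tetramethylhexadeca-6,10,14-trien-3-ol (same spatial arrangement at the carbinol carbon as 4; formally 3S because boron ranks below carbon) | CC(C)=CCC/C(C)=C/CC/C(C)=C/CC[C@@](C)(O)CCB1C2CCCC1CCC2 | intermediate
8 | 4-[(3R,6E,10E)-3-hydroxy-3,7,11,15-tetramethylhexadeca-6,10,14-trien-1-yl]-2,3,6-trimethylphenol | CC(C)=CCC/C(C)=C/CC/C(C)=C/CC[C@@](C)(O)CCc1cc(C)c(O)c(C)c1C | intermediate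
9 | (2R)-2,6,7,9-tetramethyl-2-[(3E,7E)-4,8,12-trimethyltrideca-3,7,11-trien-1-yl]-1-oxaspiro[4.5]deca-6,9-dien-8-one (C5 epimers) | CC(C)=CCC/C(C)=C/CC/C(C)=C/CC[C@]1(C)CCC2(O1)C=C(C)C(=O)C(C)=C2C | intermediate
10 | (R)-α-tocotrienol, (2R)-2,5,7,8-tetramethyl-2-[(3E,7E)-4,8,12-trimethyltrideca-3,7,11-trien-1-yl]chroman-6-ol | CC(C)=CCC/C(C)=C/CC/C(C)=C/CC[C@]1(C)CCc2c(C)c(O)c(C)c(C)c2O1 | target

**Step count:** 6 steps in total. The longest linear sequence is 5 steps (1, 2, 4, 5, 6).

**Steps most likely to fail**

Step 6. The Lewis acid may open the spiro ether toward a quinone methide. The activated dienone or adventitious acid may engage the trisubstituted alkenes, or the migration may stall.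
- The fallback makes O1–C8a by cross-coupling instead of by dearomatisation and shift, so it also bypasses step 5. It sets out from 5 and from borane 7 and comes back at 10.
- Para-bromination of 5 (NBS, MeCN) should give 4-bromo-2,3,6-trimethylphenol F1.
- Iodination of the last free ring position (NIS, cat. TfOH) should give 4-bromo-3-iodo-2,5,6-trimethylphenol F2.
- Silylation (TBSCl, imidazole, DMF) gives its tert-butyldimethylsilyl ether F3.
- A B-alkyl Suzuki–Miyaura coupling of 7 at the C–I bond only (PdCl2(dppf), aq NaOH, rt) gives the bromoaryl tertiary alcohol F4.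
- An intramolecular Buchwald–Hartwig-type C–O coupling follows (Pd(OAc)2, bulky di-tert-butylbiarylphosphine, Cs2CO3, toluene, 80 °C). The tertiary alkoxide has no β-hydrogen, and the C2–O bond is retained. This closes the pyran ring to O-TBS-(R)-α-tocotrienol F5.
- TBAF then converts F5 into 10.

Step 2. Facial discrimination in the Cu–B addition may be insufficient, or direct SN2 substitution may compete.
- The fallback reads the stereocenter from the E-alkene by a sigmatropic shift. It sets out from 1 and comes back at 4.
- PBr3 (Et2O, 0 °C) gives geranylgeranyl bromide F6.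
- Dibenzylamine with K2CO3 gives N,N-dibenzylgeranylgeranylamine F7.
- One equivalent of mCPBA at −20 °C gives the amine N-oxide F8, since N-oxidation outruns epoxidation.
- A [2,3]-Meisenheimer rearrangement catalysed by a planar-chiral palladacycle is stereospecific with respect to the alkene geometry. It gives O-[(R)-geranyllinalyl]-N,N-dibenzylhydroxylamine F9.
- Zn/AcOH cleaves the N–O bond of F9 to give 4.

Step 4. Oxidative addition of the electron-rich iodophenolate may be slow. The neighbouring alkoxide may sequester the borane, or protodeboronation may occur.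
- The fallback forms the aryl–carbon bond by alkene arylation and adjusts the oxidation level afterwards. It sets out from 4 and 6 and comes back at 8.
- A Heck reaction (Pd(OAc)2, Bu4NCl, NaHCO3, DMF, 70 °C) on the vinyl group gives the (E)-styryl carbinol F10. The vinyl group cannot isomerise to a ketone because the carbinol is tertiary.
- Diimide (2-nitrobenzenesulfonylhydrazide, Et3N) reduces the single disubstituted alkene in preference to the trisubstituted ones, giving 8.

**Further compounds**
F1 | step 6 | 4-bromo-2,3,6-trimethylphenol | Cc1cc(Br)c(C)c(C)c1O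
F2 | step 6 | 4-bromo-3-iodo-2,5,6-trimethylphenol | Cc1c(I)c(Br)c(C)c(C)c1O
F3 | step 6 | (4-bromo-3-iodo-2,5,6-trimethylphenoxy)(tert-butyl)dimethylsilane | Cc1c(I)c(Br)c(C)c(C)c1O[Si](C)(C)C(C)(C)C
F4 | step 6 | (3R,6E,10E)-1-[2-bromo-5-(tert-butyldimethylsilyloxy)-3,4,6-trimethylphenyl]-3,7,11,15-tetramethylhexadeca-6,10,14-trien-3-ol | CC(C)=CCC/C(C)=C/CC/C(C)=C/CC[C@@](C)(O)CCc1c(Br)c(C)c(C)c(O[Si](C)(C)C(C)(C)C)c1C
F5 | step 6 | O-(tert-butyldimethylsilyl)-(R)-α-tocotrienol | CC(C)=CCC/C(C)=C/CC/C(C)=C/CC[C@]1(C)CCc2c(C)c(O[Si](C)(C)C(C)(C)C)c(C)c(C)c2O1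
F6 | step 2 | (2E,6E,10E)-geranylgeranyl bromide | CC(C)=CCC/C(C)=C/CC/C(C)=C/CC/C(C)=C/CBr
F7 | step 2 | N,N-dibenzyl-(2E,6E,10E)-geranylgeranylamine | CC(C)=CCC/C(C)=C/CC/C(C)=C/CC/C(C)=C/CN(Cc1ccccc1)Cc1ccccc1
F8 | step 2 | N,N-dibenzyl-(2E,6E,10E)-geranylgeranylamine N-oxide | CC(C)=CCC/C(C)=C/CC/C(C)=C/CC/C(C)=C/C[N+]([O-])(Cc1ccccc1)Cc1ccccc1
F9 | step 2 | O-[(3R,6E,10E)-3,7,11,15-tetramethylhexadeca-1,6,10,14-tetraen-3-yl]-N,N-dibenzylhydroxylamine | CC(C)=CCC/C(C)=C/CC/C(C)=C/CC[C@@](C)(ON(Cc1ccccc1)Cc1ccccc1)C=C
F10 | step 4 | 4-[(1E,3R,6E,10E)-3-hydroxy-3,7,11,15-tetramethylhexadeca-1,6,10,14-tetraen-1-yl]-2,3,6-trimethylphenol | CC(C)=CCC/C(C)=C/CC/C(C)=C/CC[C@@](C)(O)/C=C/c1cc(C)c(O)c(C)c1C
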